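Impurity cannot take more enzyme than its own charge if the suspect step enzyme + impurity → spent catalyst runs one for one. In the flask impurity is the limiting reagent of that step, so the loss has a ceiling, the titration share: impurity charged over enzyme charged, here 23.3%.

the same everywhere: impurity 0.14 µM

| run | substrate | enzyme | remark |
|---|---|---|---|
| Friday's | 0.034 M | 0.60 µM | run made earlier |
| Monday's | 0.075 M | 0.60 µM | run made earlier |
| Wednesday's | 0.050 M | 1.2 µM | run made earlier |
| flask | 0.050 M | 0.60 µM |  |

| run | time / h | target / % | substrate / % |
|---|---|---|---|
| Friday's | 0.417 | 34 | 8 |
| Friday's | 0.667 | 28 | 6 |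
| Friday's | 0.833 | 26 | 8 |
| Friday's | 1.33 | 21 | 10 |
| Friday's | 2.00 | 16 | 6 |
| Friday's | 3.00 | 12 | 7 |
| Friday's | 5.00 | 6 | 1 |
| Monday's | 0.250 | 19 | 9 |
| Monday's | 0.667 | 17 | 8 |
| Monday's | 1.33 | 11 | 4 |
| Monday's | 2.00 | 7 | 2 |
| Monday's | 3.00 | 4 | 3 |
| Monday's | 4.00 | 5 | 2 |
| Monday's | 5.00 | 6 | 2 |
| Wednesday's | 0.417 | 27 | 13 |
| Wednesday's | 1.33 | 16 | 6 |
| Wednesday's | 2.00 | 12 | 1 |
| Wednesday's | 3.00 | 7 | 3 |
| Wednesday's | 5.00 | 5 | 2 |

(standard deviation of a reading: 1.5 percentage points)

- a species is counted by the substrate in it: one self-condensation product counts as two
- on the list of suspects stand: substrate + enzyme <-> complex; complex <-> enzyme + target; 2 substrate -> self-condensation product; enzyme + impurity -> spent catalyst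

- factor on the rate of making target when 20% of the substrate are converted if enzyme is charged twice over
- factor on the rate when 20% of the substrate are converted if enzyme is charged at 0.12 µM instead

The next plate hangs on when this share is paid. If titration is finished at the moment asked about, the doubled charge gains a factor 2.30. At 0.12 µM the share is 117%, so a finished titration would leave that well without free enzyme. If the rate at that moment still follows the whole charge, the factors are 2 and 0.200. The readings do not part these two pictures. Monday's first reading, at 0.250 h, has substrate down to 9%, so its conversion is already more than the 20% asked about. Wednesday's run lowers the share to 11.7% through its larger charge of enzyme, but its first reading, at 0.417 h, has substrate at 13%, also past the conversion asked about. The reckoning made here therefore keeps the 0.12 µM well on the plate, since it is the charge at which the two pictures differ between nothing and 0.200.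

The forecast gives 2.2 and 0.03, and says of the low charge: “The data cannot settle this.”

The flask gives 2.03 and 0.193.

    substrate + enzyme ⇌ complex (K = 30.0 /M, k = 9000 /M/s)
    complex ⇌ enzyme + target (K = 0.0860 M, k = 570 /s)
    2 substrate → self-condensation product (k = 0.0860 /M/s)
    enzyme + impurity → spent catalyst (k = 72000 /M/s)

The ceiling is reached in the flask: after 0.800 h spent catalyst stands at 23.3% of the catalyst and impurity at 0%. But the moment asked about comes at 0.375 min, earlier than 1.65 min, one over the rate per enzyme of poisoning with impurity as charged. The run without that step stands at 1.12 times the actual rate, so poisoning, a part of what shapes that rate, has cost 10.7% of it there, against the ceiling of 23.3%. At 0.12 µM the share is 117%, yet the factor on the rate is 0.193, beside the charge ratio of 0.200. The path from 2 substrate to self-condensation product has a part in this: the apparent order in enzyme at that conversion is 1.0, and 1.3 in the run without that path.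

The data stem from a simulated flask on assumed constants, and the scatter is random.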